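The 3,4-dihydro-2H-pyran ring is cut into acetaldehyde (ring O1, C2 and its methyl) and an acyclic C3–C4–C5=C6 chain. The key step exploits two features: C3 is alpha to the formyl carbon, hence an enolate carbon, and O1–C6=C5–CO2Me is a vinylogous carbonate that can be closed by vinylic substitution. An auxiliary-controlled syn aldol of a C3 titanium enolate (formyl carried as an N-acylthiazolidinethione) with acetaldehyde forms C2–C3 and sets C2 and C3; acid then lets the new C2 oxygen displace dimethylamine from C6 of an enamino ester, closing the ring. The precursor's only skeletal stereocentre, C4, comes from desymmetrising alcoholysis of a glutaric anhydride with dibenzyl hydroxytyrosol.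

Key step: step 8

Remark: pyran numbering (O1, C2-CH3, C3-CHO, C4-CH2CO2R, C5-CO2Me, C6) is used for all precursors. It is assumed that the quinidine-derived catalyst in step 6 gives (S)-9 (otherwise its quinine-derived pseudoenantiomer is used) and that methanetriacetic acid is commercial. The enamine geometry (drawn E) has no consequence.

Step 1
Reactants: 1 hydroxytyrosol (4-(2-hydroxyethyl)benzene-1,2-diol)
Product: 2 2-[3,4-bis(benzyloxy)phenyl]ethan-1-ol
Conditions: BnBr (2.2 eq), K2CO3, acetone, reflux
Reagents that add atoms: benzyl bromide, BrCc1ccccc1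
Why: Williamson ether synthesis; carbonate deprotonates only the two phenols, so the aliphatic hydroxyl should stay free for step 6.

Step 2
Reactants: 3 methanetriacetic acid
Product: 4 trimethyl methanetriacetate
Conditions: MeOH, H2SO4 (cat.), reflux
Reagents that add atoms: methanol, CO
Why: Fischer esterification driven by excess methanol; the C3-symmetric triester has three equivalent CH2 groups, so the next step has no regiochemical issue.

Step 3
Reactants: 4 trimethyl methanetriacetate
Product: 6 dimethyl 3-[(1E)-1-(dimethylamino)-3-methoxy-3-oxoprop-1-en-2-yl]pentanedioate, via sodium formyl-ester enolate 5 (not isolated)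
Conditions: NaH (1.2 eq), HCO2Me, THF, 0 °C to rt; then Me2NH·HCl, MeOH, rt
Reagents that add atoms: methyl formate, COC=O; dimethylamine hydrochloride, CNC.Cl
Why: Crossed Claisen formylation of one of three equivalent ester CH2 groups (the anionic product should resist a second formylation), then condensation with dimethylamine to the enamino ester, a latent C6 formyl group that is inert to base and unlocked by acid.

Step 4
Reactants: 6 dimethyl 3-[(1E)-1-(dimethylamino)-3-methoxy-3-oxoprop-1-en-2-yl]pentanedioate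
Product: 7 3-[(1E)-1-(dimethylamino)-3-methoxy-3-oxoprop-1-en-2-yl]pentanedioic acid
Conditions: LiOH (2.2 eq), THF/H2O, 0 °C; then 1 M HCl to pH 4, 0 °C
Reagents that add atoms: lithium hydroxide, [Li+].[OH-]
Why: Saponification should take only the two saturated methyl esters, because the vinylogous carbamate ester is strongly deactivated towards hydroxide.

Step 5
Reactants: 7 3-[(1E)-1-(dimethylamino)-3-methoxy-3-oxoprop-1-en-2-yl]pentanedioic acid
Product: 8 methyl (2E)-3-(dimethylamino)-2-(2,6-dioxooxan-4-yl)prop-2-enoate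
Conditions: Ac2O, 60 °C; evaporate with toluene
Reagents that add atoms: none
Why: Cyclodehydration of a 3-substituted glutaric acid to the six-membered anhydride via the mixed anhydride; the fully substituted enamine carbon cannot be acylated.

Step 6
Reactants: 8 methyl (2E)-3-(dimethylamino)-2-(2,6-dioxooxan-4-yl)prop-2-enoate; 2 2-[3,4-bis(benzyloxy)phenyl]ethan-1-ol
Product: 9 (3S)-5-{2-[3,4-bis(benzyloxy)phenyl]ethoxy}-3-[(1E)-1-(dimethylamino)-3-methoxy-3-oxoprop-1-en-2-yl]-5-oxopentanoic acid
Conditions: quinidine-derived 9-amino-9-deoxy-epi bis(trifluoromethyl)benzenesulfonamide catalyst (10 mol %), MTBE, -20 °C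
Reagents that add atoms: none
Why: Cinchona-catalysed desymmetrising alcoholysis of a prochiral 3-substituted glutaric anhydride; the bifunctional catalyst activates the alcohol by general base and one enantiotopic carbonyl by hydrogen bonding, which sets C4 and installs the final ester in one step.

Step 7
Reactants: 9 (3S)-5-{2-[3,4-bis(benzyloxy)phenyl]ethoxy}-3-[(1E)-1-(dimethylamino)-3-methoxy-3-oxoprop-1-en-2-yl]-5-oxopentanoic acid; 10 (4R)-4-benzyl-1,3-thiazolidine-2-thione
Product: 11 2-[3,4-bis(benzyloxy)phenyl]ethyl (3S)-5-[(4R)-4-benzyl-2-sulfanylidene-1,3-thiazolidin-3-yl]-3-[(1E)-1-(dimethylamino)-3-methoxy-3-oxoprop-1-en-2-yl]-5-oxopentanoate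
Conditions: EDC·HCl, DMAP (cat.), CH2Cl2, 0 °C to rt
Reagents that add atoms: none
Why: Carbodiimide-mediated (Steglich-type) N-acylation of the thiazolidinethione; it turns the C7 acid into a chelating imide that is easily enolised and later reducible to the aldehyde.

Step 8
Reactants: 11 2-[3,4-bis(benzyloxy)phenyl]ethyl (3S)-5-[(4R)-4-benzyl-2-sulfanylidene-1,3-thiazolidin-3-yl]-3-[(1E)-1-(dimethylamino)-3-methoxy-3-oxoprop-1-en-2-yl]-5-oxopentanoate; 12 acetaldehyde
Product: 15 methyl (2S,3R,4R)-4-(2-{2-[3,4-bis(benzyloxy)phenyl]ethoxy}-2-oxoethyl)-3-{[(4R)-4-benzyl-2-sulfanylidene-1,3-thiazolidin-3-yl]carbonyl}-2-methyl-3,4-dihydro-2H-pyran-5-carboxylate, via chlorotitanium (Z)-enolate 13 (not isolated), via syn-aldol adduct 14 (not isolated)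
Conditions: TiCl4 (1.1 eq), i-Pr2NEt (1.2 eq), NMP (2 eq), CH2Cl2, 0 °C; MeCHO (3 eq), -78 to 0 °C; then TFA (5 eq), 0 °C to rt
Reagents that add atoms: none
Why: Soft enolisation (TiCl4/i-Pr2NEt) of the imide, the only carbonyl acidified by chelation, gives the chlorotitanium (Z)-enolate 13, which adds to acetaldehyde through a chair Zimmerman–Traxler transition state (Evans-type syn aldol of an N-acylthiazolidinethione, the closest known reaction) and forms C2–C3. With NMP filling the extra titanium site the thiocarbonyl is not chelated, the (4R)-benzyl group shields one enolate face and fixes C3 as R, the (Z)-geometry relays this to C2 (S, syn), and the auxiliary should override the weak bias of the existing C4 centre. On adding TFA the enamino ester of 14 is C-protonated and the C2 hydroxyl attacks C6 (6-endo-trig conjugate addition, equivalent to 6-exo-trig capture of the iminium form); dimethylamine is then expelled as its salt and the C5=C6 enol ether is regenerated, the closest known reactions being the acid-induced closure of hydroxy enaminones to dihydropyranones and the acid-mediated exchange of beta-aminoacrylates with alcohols. The closure creates no stereocentre and touches none. The selectivity needed is attack of the hydroxyl at C6 instead of lactonisation onto the side-chain ester; it should be secured because the protonated vinylogous carbamate is far more electrophilic than an ester and the amine leaves irreversibly.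

Step 9
Reactants: 15 methyl (2S,3R,4R)-4-(2-{2-[3,4-bis(benzyloxy)phenyl]ethoxy}-2-oxoethyl)-3-{[(4R)-4-benzyl-2-sulfanylidene-1,3-thiazolidin-3-yl]carbonyl}-2-methyl-3,4-dihydro-2H-pyran-5-carboxylate
Product: 16 methyl (2S,3R,4R)-4-(2-{2-[3,4-bis(benzyloxy)phenyl]ethoxy}-2-oxoethyl)-3-formyl-2-methyl-3,4-dihydro-2H-pyran-5-carboxylate
Conditions: DIBAL-H (1.2 eq), CH2Cl2, -78 °C; Rochelle salt work-up
Reagents that add atoms: none
Why: Partial reduction of the twisted, thione-activated imide to a stable tetrahedral aluminate that releases the aldehyde on work-up, expected to be faster than ester reduction at -78 °C; C3 keeps its configuration, which is also the favoured trans,trans arrangement.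

Step 10
Reactants: 16 methyl (2S,3R,4R)-4-(2-{2-[3,4-bis(benzyloxy)phenyl]ethoxy}-2-oxoethyl)-3-formyl-2-methyl-3,4-dihydro-2H-pyran-5-carboxylate
Product: 17 methyl (2S,3R,4R)-4-{2-[2-(3,4-dihydroxyphenyl)ethoxy]-2-oxoethyl}-3-formyl-2-methyl-3,4-dihydro-2H-pyran-5-carboxylate (target)
Conditions: H2 (1 atm), 10% Pd/C, EtOAc, rt
Reagents that add atoms: none
Why: Hydrogenolysis of the two aryl benzyl ethers; the aliphatic aldehyde and the push-pull enol ether C=C should not be reduced under these neutral conditions, and no stereocentre is at risk.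

Compound list
1 | hydroxytyrosol, 4-(2-hydroxyethyl)benzene-1,2-diol | OCCc1ccc(O)c(O)c1 | starting material
2 | 2-[3,4-bis(benzyloxy)phenyl]ethan-1-ol | OCCc1ccc(OCc2ccccc2)c(OCc2ccccc2)c1 | intermediate
3 | methanetriacetic acid, 3-(carboxymethyl)pentanedioic acid | OC(=O)CC(CC(=O)O)CC(=O)O | starting material
4 | trimethyl methanetriacetate, dimethyl 3-(2-methoxy-2-oxoethyl)pentanedioate | COC(=O)CC(CC(=O)OC)CC(=O)OC | intermediate
5 | sodium enolate of dimethyl 3-(1-methoxy-1,3-dioxopropan-2-yl)pentanedioate (not isolated) | [Na+].[O-]C=C(C(CC(=O)OC)CC(=O)OC)C(=O)OC | intermediate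
6 | dimethyl 3-[(1E)-1-(dimethylamino)-3-methoxy-3-oxoprop-1-en-2-yl]pentanedioate | CN(C)/C=C(\C(CC(=O)OC)CC(=O)OC)C(=O)OC | intermediate
7 | 3-[(1E)-1-(dimethylamino)-3-methoxy-3-oxoprop-1-en-2-yl]pentanedioic acid | CN(C)/C=C(\C(CC(=O)O)CC(=O)O)C(=O)OC | intermediate
8 | methyl (2E)-3-(dimethylamino)-2-(2,6-dioxooxan-4-yl)prop-2-enoate | CN(C)/C=C(\C1CC(=O)OC(=O)C1)C(=O)OC | intermediate
9 | (3S)-5-{2-[3,4-bis(benzyloxy)phenyl]ethoxy}-3-[(1E)-1-(dimethylamino)-3-methoxy-3-oxoprop-1-en-2-yl]-5-oxopentanoic acid | OC(=O)C[C@H](/C(=C\N(C)C)C(=O)OC)CC(=O)OCCc1ccc(OCc2ccccc2)c(OCc2ccccc2)c1 | intermediate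
10 | (4R)-4-benzyl-1,3-thiazolidine-2-thione | S=C1N[C@H](Cc2ccccc2)CS1 | starting material
11 | 2-[3,4-bis(benzyloxy)phenyl]ethyl (3S)-5-[(4R)-4-benzyl-2-sulfanylidene-1,3-thiazolidin-3-yl]-3-[(1E)-1-(dimethylamino)-3-methoxy-3-oxoprop-1-en-2-yl]-5-oxopentanoate | O=C(C[C@H](/C(=C\N(C)C)C(=O)OC)CC(=O)OCCc1ccc(OCc2ccccc2)c(OCc2ccccc2)c1)N1[C@H](Cc2ccccc2)CSC1=S | intermediate
12 | acetaldehyde | CC=O | starting material
13 | trichlorotitanium (Z)-enolate of 11 (not isolated) | Cl[Ti](Cl)(Cl)O/C(=C\[C@H](/C(=C\N(C)C)C(=O)OC)CC(=O)OCCc1ccc(OCc2ccccc2)c(OCc2ccccc2)c1)N1[C@H](Cc2ccccc2)CSC1=S | intermediate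
14 | 2-[3,4-bis(benzyloxy)phenyl]ethyl (3R,4R,5S)-4-{[(4R)-4-benzyl-2-sulfanylidene-1,3-thiazolidin-3-yl]carbonyl}-3-[(1E)-1-(dimethylamino)-3-methoxy-3-oxoprop-1-en-2-yl]-5-hydroxyhexanoate (syn-aldol adduct, not isolated) | O[C@@H](C)[C@H](C(=O)N1[C@H](Cc2ccccc2)CSC1=S)[C@H](/C(=C\N(C)C)C(=O)OC)CC(=O)OCCc1ccc(OCc2ccccc2)c(OCc2ccccc2)c1 | intermediate
15 | methyl (2S,3R,4R)-4-(2-{2-[3,4-bis(benzyloxy)phenyl]ethoxy}-2-oxoethyl)-3-{[(4R)-4-benzyl-2-sulfanylidene-1,3-thiazolidin-3-yl]carbonyl}-2-methyl-3,4-dihydro-2H-pyran-5-carboxylate | COC(=O)C1=CO[C@@H](C)[C@H](C(=O)N2[C@H](Cc3ccccc3)CSC2=S)[C@H]1CC(=O)OCCc1ccc(OCc2ccccc2)c(OCc2ccccc2)c1 | intermediate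
16 | methyl (2S,3R,4R)-4-(2-{2-[3,4-bis(benzyloxy)phenyl]ethoxy}-2-oxoethyl)-3-formyl-2-methyl-3,4-dihydro-2H-pyran-5-carboxylate | COC(=O)C1=CO[C@@H](C)[C@H](C=O)[C@H]1CC(=O)OCCc1ccc(OCc2ccccc2)c(OCc2ccccc2)c1 | intermediate
17 | methyl (2S,3R,4R)-4-{2-[2-(3,4-dihydroxyphenyl)ethoxy]-2-oxoethyl}-3-formyl-2-methyl-3,4-dihydro-2H-pyran-5-carboxylate | COC(=O)C1=CO[C@@H](C)[C@H](C=O)[C@H]1CC(=O)OCCc1ccc(O)c(O)c1 | target

Total step count: 10. Longest linear sequence: 9 (steps 2 to 10, from methanetriacetic acid 3).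

Steps most likely to fail

Step 8. The ring closure may lag behind the aldol addition, so that the free C2 hydroxyl lactonises onto the side-chain ester or the enamine is merely hydrolysed; the Lewis-basic enamino ester may also slow the soft enolisation. The fallback sets out from 11 and comes back at 15. The titanium aldol is run alone with a buffered aqueous quench and the syn-aldol adduct 14 is isolated. Its enamino ester is hydrolysed with aqueous acetic acid in THF, and the liberated C6 formyl ester should be trapped at once by the C2 hydroxyl as the cyclic hemiacetal F1. Dehydration of F1 with catalytic PPTS in toluene over 4 Å molecular sieves should give 15.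

Step 6. Enantioselectivity or turnover may be poor with the bulky phenethyl-type alcohol 2 as nucleophile. The fallback sets out from 8 and comes back at 9. Anhydride 8 is opened with allyl alcohol, a small primary alcohol of the best-precedented kind, under the pseudoenantiomeric cinchona catalyst. This should give the allyl hemiester F2, whose free acid sits on the arm that must carry the hydroxytyrosol ester. That acid is esterified with 2 (EDC, DMAP) to the mixed diester F3, and removal of the allyl group with Pd(PPh3)4 and morpholine should release 9.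

Step 9. Hydride may attack the unhindered side-chain ester while the hindered imide is being reduced, giving over-reduction. The fallback sets out from 15 and comes back at 16. The imide is reduced completely with NaBH4 in THF/H2O, conditions that leave esters untouched, to the primary alcohol F4. Oxidation of F4 with Dess–Martin periodinane buffered with NaHCO3 should give 16.

Further compounds
F1 | step 8 | methyl (4R,5R,6S)-4-(2-{2-[3,4-bis(benzyloxy)phenyl]ethoxy}-2-oxoethyl)-5-{[(4R)-4-benzyl-2-sulfanylidene-1,3-thiazolidin-3-yl]carbonyl}-2-hydroxy-6-methyloxane-3-carboxylate (mixture at C2 and C3) | COC(=O)C1C(O)O[C@@H](C)[C@H](C(=O)N2[C@H](Cc3ccccc3)CSC2=S)[C@H]1CC(=O)OCCc1ccc(OCc2ccccc2)c(OCc2ccccc2)c1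
F2 | step 6 | (3R)-3-[(1E)-1-(dimethylamino)-3-methoxy-3-oxoprop-1-en-2-yl]-5-oxo-5-(prop-2-en-1-yloxy)pentanoic acid | C=CCOC(=O)C[C@H](/C(=C\N(C)C)C(=O)OC)CC(=O)O
F3 | step 6 | 1-{2-[3,4-bis(benzyloxy)phenyl]ethyl} 5-prop-2-en-1-yl (3R)-3-[(1E)-1-(dimethylamino)-3-methoxy-3-oxoprop-1-en-2-yl]pentanedioate | C=CCOC(=O)C[C@H](/C(=C\N(C)C)C(=O)OC)CC(=O)OCCc1ccc(OCc2ccccc2)c(OCc2ccccc2)c1
F4 | step 9 | methyl (2S,3S,4R)-4-(2-{2-[3,4-bis(benzyloxy)phenyl]ethoxy}-2-oxoethyl)-3-(hydroxymethyl)-2-methyl-3,4-dihydro-2H-pyran-5-carboxylate | COC(=O)C1=CO[C@@H](C)[C@H](CO)[C@H]1CC(=O)OCCc1ccc(OCc2ccccc2)c(OCc2ccccc2)c1
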